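Two questions stand for this flask: how much target it holds at 6.0 h, and how near saturation its dissolved gas is then.

the same everywhere: gas phase 200 mM (held)

| charge | starting material | remark | time |
|---|---|---|---|
| Tuesday's | 0.39 M | run made earlier |  |
| Thursday's | 1.5 M | run made earlier |  |
| flask | 0.77 M |  | 6.0 h |

- Tuesday's (time / h: target / %): 1.33: 40.9; 3.00: 30.9; 4.00: 26.9; 6.00: 19.3; 8.00: 13.4
- Thursday's (time / h: target / %): 0.667: 13.4; 2.00: 14.7; 3.00: 12.7; 5.00: 9.1; 8.00: 5.5

(standard deviation of a reading: 0.5 percentage points)

1. how much target there is at 6.0 h, in percent of the starting material charged
2. concentration of dissolved gas in solution at 6.0 h, in percent of saturation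

- the numbers in the tables scatter with a standard deviation of 0.5 percentage points
- at the start none of the gas phase is in solution

You can get far with a bench rule: once a product is no longer being made, count its half-lives. In Tuesday's run, the target falls from 30.9% at 3.00 h to 13.4% at 8.00 h. That gives the target's late half-life, the time in which a first-order loss takes half of what stands, as 4.15 h. Thursday's run, with its heavier charge, gives 4.14 h over the same times.

The rule has a border. Between 0.667 h and 2.00 h in Thursday's run, this half-life predicts a factor of 0.800, but the readings give 1.10, a rise. So I start counting at 3.00 h.

This flask's charge is twice Tuesday's and half Thursday's, so I take the middle by ratio of the two readings at 3.00 h, 19.8%. Counting on to 6.0 h gives me 12.0%. I add no figure of my own for the gas.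

The forecast gives 12% and 97%: “The late points of both runs fall with the same first-order constant”. Its target figure and mine rest on the same readings, so their closeness checks nothing.

The flask gives 12.3% of target and 99.3% of saturation.

    gas phase ⇌ dissolved gas, rate k1*(csat - [dissolved gas]) (kL = 0.00340 s⁻¹)
    starting material + dissolved gas → target (k = 0.00230 M⁻¹ s⁻¹)
    dissolved gas + target → over-reacted product (k = 2.60 × 10⁻⁴ M⁻¹ s⁻¹)
    starting material + target → side product (k = 0.00130 M⁻¹ s⁻¹)

At 6.00 h, this flask makes dissolved gas 1.02 times as fast as it uses it, each step taken net. At 0.474 h in this flask, the step into target used gas 21 times as fast as the step into over-reacted product. By 3.00 h this flask holds 0.101% of starting material and 0.197 M of dissolved gas, and from there on the target's loss can be treated as pseudo-first-order. From this flask's 21.3% at 3.00 h, the half-life read from Tuesday's run gives 12.9% at 6.0 h. Counted on from 12.3% to 10 h in the same flask, it gives 6.31%, and that flask stands at 5.82%.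

The readings stem from a simulated flask for substances that don't exist; the scatter is artificial.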